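The readings come from a simulation for an exercise; noise was put on by code.

**Two runs.** Product stands at 67% after 1.00 min in the dusk run and at 65% in the midnight run, though free base rises from 0.55 equiv to 0.83 equiv. That gap of 2 percentage points stands against a scatter of 2 points on each reading, so I read the two runs as one.

all flasks: electrophile 0.10 M
- dusk: nucleophile 1 equiv; free base 0.55 equiv; run made earlier
- midnight: nucleophile 1 equiv; free base 0.83 equiv; run made earlier
- flask: nucleophile 1.00 equiv; free base 1.10 equiv; time 6.0 min

| run | time / min | electrophile / % | product / % |
|---|---|---|---|
| dusk | 0.200 | 67 | 34 |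
| dusk | 0.500 | 49 | 52 |
| dusk | 1.00 | 31 | 67 |
| dusk | 1.50 | 21 | 75 |
| dusk | 2.00 | 19 | 80 |
| dusk | 3.00 | 16 | 84 |
| dusk | 4.00 | 10 | 87 |
| midnight | 0.250 | 61 | 37 |
| midnight | 0.417 | 58 | 50 |
| midnight | 0.667 | 41 | 57 |
| midnight | 1.00 | 33 | 65 |
| midnight | 1.50 | 25 | 75 |
| midnight | 2.50 | 13 | 80 |
| midnight | 4.00 | 14 | 84 |

(each reading ± 2 percentage points)

- part of the electrophile that has reacted at 6.0 min
- share of the unused nucleophile that is free and not bound as protonated nucleophile, at 6.0 min

**One number.** With equal charges of electrophile and nucleophile, I treat the decay as second-order, so the fraction of electrophile left is 1/(1 + Da). The electrophile read at 1.00 min in the two runs gives k[electrophile] = 2.13 min⁻¹, a value that carries their scatter. The Damköhler number Da = k[electrophile]t, the time of the flask measured in units of the first half-life of 0.469 min, is then 12.8. My reckoning for this flask is 92.7% reacted.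

**Its test.** At 4.00 min the same reckoning leaves 10.5%, between the readings of 10% (dusk) and 14% (midnight). But Da holds nothing on binding, so for the free share of nucleophile I have no number.

**The result.** The forecast says 93% of the electrophile reacted (90% to 95.5%) and a free share of 90% (65% to 99%), the latter with the words “This part is a guess.” The flask gives 92.8% reacted and a free share of 66.3%.

    acid set free + free base ⇌ salt of the base, settled at all times (K = 13.0 M⁻¹)
    crystals ⇌ acid set free, rate k2*(cs2 - [acid set free]) while solid is left; crystals form when [acid set free] > cs2 (solubility = 1.10 mM, k = 5.20 s⁻¹)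
    electrophile + nucleophile → acid set free + product (k = 0.540 M⁻¹ s⁻¹)
    nucleophile + acid set free ⇌ protonated nucleophile, settled at all times (K = 460 M⁻¹)

**The comparison.** In the flask at 0.390 min the half-life of nucleophile by the step from electrophile and nucleophile to product is 0.40 min, short against 6.0 min, and at 3.00 min that step has 93% of its turnover up to 6.0 min behind it. At 6.00 min this flask holds 0.00244 M of protonated nucleophile beside 4.8% of the nucleophile charge still unbound, while 99% of the free base stands unbound.

**Neighbour flask.** With 0.025 M of electrophile, the same equivalents and the same time, Da falls with the charge to 3.19, which gives 76.1% reacted. The computed neighbour gives 76.7%.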